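If one earlier run is to forecast this flask, the examination starts with what that run can be made to say.

- larch: starting complex 10 mM; incoming ligand 2 equiv (fed, over 25 h); protic impurity 1.5 mM; run made earlier
- flask: starting complex 10 mM; incoming ligand 2.00 equiv (fed, over 25 h); protic impurity 1.00 mM; time 15 d

larch run (percent of the starting complex charged)

| time / h | complex with one exchanged / % | starting complex / % |
|---|---|---|
| 5.00 | 0 | 101.0 |
| 12.0 | 0.9 | 99.1 |
| 25.0 | 7.4 | 91.4 |
| 40.0 | 16.1 | 79.8 |

(scatter of a reading: 1 percentage point)

- what may be going on: leaving ligand -> by-product carried off; complex with one exchanged + incoming ligand <-> leaving ligand + complex with two exchanged; starting complex + incoming ligand <-> leaving ligand + complex with one exchanged; complex with one exchanged <-> isomer of the product; protic impurity + incoming ligand -> quenched reagent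
- no earlier run changes the charge of protic impurity; that part of a forecast is a guess

1. the best time, 15 d at the latest, for complex with one exchanged
2. the amount of complex with one exchanged, in percent of the starting complex charged, at that time

*How fast is the exchange?* After the feed in the larch run, c(starting complex) falls from 91.4 % to 79.8 % between 25.0 h and 40.0 h, a pseudo-first-order constant of 0.00905 /h. I take c(incoming ligand) over that interval in the larch run as 17.1 mM, the charge less the protic impurity and the mean exchanged. Dividing gives 5.30 × 10⁻⁴ /mM/h, the exchange constant: loss rate of starting complex per unit of c(incoming ligand).

*And the drain on the complex with one exchanged?* Its balance over the same interval leaves a first-order drain of 0.0166 /h. That is a difference of readings with a scatter of 1 percentage point, so it is the weak spot.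

*Where does the flask peak?* For consecutive irreversible first-order steps, the maximum comes at the logarithm of the ratio of the two constants over their difference. With 19.0 mM of ligand available in the flask, I reckon the exchange at 0.0101 /h and the peak 76.6 h after the mid-point of the feed.

*But the exchange consumes ligand. What then?* Putting that answer back, the mean ligand over the interval is 16.3 mM, so the exchange runs at 0.00865 /h and the interval becomes 82.1 h. Adding 12.5 h to reach the mid-point of the feed, my reckoning for the flask is 3.94 d and 25.7 %.

The forecast, from the same run, says 27 % at 4 d, and warns: “A reversible isomerisation could push the best time much later”.

    leaving ligand → by-product carried off (k = 0.0130 /h)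
    complex with one exchanged + incoming ligand ⇌ leaving ligand + complex with two exchanged (K = 0.950, k = 0.0410 /M/h)
    starting complex + incoming ligand ⇌ leaving ligand + complex with one exchanged (K = 3.80, k = 0.460 /M/h)
    complex with one exchanged ⇌ isomer of the product (K = 3.00, k = 0.0150 /h)
    protic impurity + incoming ligand → quenched reagent (k = 45.0 /M/h)

The flask peaks at 26.2 % after 5.16 d. By this step alone, both ways together, the isomerisation relaxes with a half-life of 1.44 d, shorter than the 15 d allowed, and at the best time the isomer of the product in the flask stands at 27.0 %. From the end of the feed to that time, 5.30 × 10⁻⁴ /mM/h with the mean simulated ligand gives 39.6 % of starting complex, less than the 45.4 % present. In the neighbour charged with 0.800 equiv, from the mid-point of the feed to 15 d, the mean of 7.00 mM, the charge less the protic impurity, and the final 2.28 mM of ligand gives 42.5 % of starting complex, less than the simulated 53.4 %.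

(The numbers in the tables stem from a simulated flask for an exercise, noise included.)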